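**Retrosynthetic overview**
- The target comes from cation exchange and one global hydrogenolysis of three benzyl ethers. The precursor is the 6,7-bis-sulfate salt of 5,3',4'-tri-O-benzyl-6-hydroxyluteolin. Its two O–S bonds are made on a flavone whose only free OH groups are 6-OH and 7-OH.
- That 6,7-catechol comes from the new step, which forms the O1–C8a bond and ring C. An acyclic 1-(2-benzyloxy-3,4-dihydroxyphenyl)-3-aryl-1,3-diketone is oxidised to its o-quinone, and the enol oxygen adds to it intramolecularly.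
- The diketone comes from a crossed Claisen condensation (C2–C3 bond) of protected gallacetophenone with methyl 3,4-bis(benzyloxy)benzoate.
- The 2',3',4'-oxygens of gallacetophenone become O5, O6 and O7, because closure uses its only ortho C–H and not the 2'-OH.
- Ring order: rings A and B are bought. Ring C (the 4-pyranone) is the only ring formed, in step 6.

**Assumption:** the target has no stereocentre or other stereo-element (flat, achiral flavone), so "single enantiomer" needs no action. The target is taken as the free bis(hydrogen sulfate) drawn in the SMILES.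

**Route**

Step 1
Reactants: 1 2',3',4'-trihydroxyacetophenone (gallacetophenone)
Product: 2 1-[2-hydroxy-3,4-bis(methoxymethoxy)phenyl]ethanone
Conditions: MOMCl (2.3 equiv), K2CO3 (3 equiv), acetone, N2, 0 °C to rt
Reagents that add atoms: chloromethyl methyl ether (MOMCl), COCCl
Why: Williamson-type O-alkylation (MOM acetal protection) in which the 2'-OH is locked in a hydrogen bond to the acetyl C=O, so only the 3'- and 4'-OH react and no stereocentre is formed.

Step 2
Reactants: 2 1-[2-hydroxy-3,4-bis(methoxymethoxy)phenyl]ethanone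
Product: 3 1-[2-(benzyloxy)-3,4-bis(methoxymethoxy)phenyl]ethanone
Conditions: BnBr (1.3 equiv), K2CO3 (2 equiv), KI (cat.), DMF, 70 °C
Reagents that add atoms: benzyl bromide, BrCc1ccccc1
Why: Williamson ether synthesis under forcing carbonate/DMF conditions alkylates the chelated 2'-OH, which puts a hydrogenolysable group on the future O5 and blocks the ordinary cyclisation through this oxygen.

Step 3
Reactants: 4 methyl 3,4-dihydroxybenzoate
Product: 5 methyl 3,4-bis(benzyloxy)benzoate
Conditions: BnBr (2.4 equiv), K2CO3 (3 equiv), DMF, 60 °C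
Reagents that add atoms: benzyl bromide, BrCc1ccccc1
Why: Williamson ether synthesis on both acidic phenols of an ester that is inert to carbonate.

Step 4
Reactants: 3 1-[2-(benzyloxy)-3,4-bis(methoxymethoxy)phenyl]ethanone; 5 methyl 3,4-bis(benzyloxy)benzoate
Product: 6 1-[2-(benzyloxy)-3,4-bis(methoxymethoxy)phenyl]-3-[3,4-bis(benzyloxy)phenyl]propane-1,3-dione (mainly enol)
Conditions: NaH (2.5 equiv), THF, reflux; AcOH quench, 0 °C
Reagents that add atoms: none
Why: Crossed Claisen condensation in which only 3 is enolisable, 5 cannot self-condense, and irreversible deprotonation of the β-diketone drives the equilibrium, while MOM and benzyl ethers are base-stable.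

Step 5
Reactants: 6 1-[2-(benzyloxy)-3,4-bis(methoxymethoxy)phenyl]-3-[3,4-bis(benzyloxy)phenyl]propane-1,3-dione
Product: 7 1-[2-(benzyloxy)-3,4-dihydroxyphenyl]-3-[3,4-bis(benzyloxy)phenyl]propane-1,3-dione
Conditions: HCl (1.25 M in MeOH), THF, 45 °C, N2
Reagents that add atoms: none
Why: Acid-catalysed acetal exchange (MOM cleavage) frees only the 3',4'-catechol, the benzyl ethers survive dilute HCl, and the diketone cannot cyclodehydrate because no ortho-OH is free.

Step 6
Reactants: 7 1-[2-(benzyloxy)-3,4-dihydroxyphenyl]-3-[3,4-bis(benzyloxy)phenyl]propane-1,3-dione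
Product: 10 5-(benzyloxy)-2-[3,4-bis(benzyloxy)phenyl]-6,7-dihydroxy-4H-chromen-4-one, via acyclic ortho-quinone 8 (not isolated), via flavone ortho-quinone 9 (not isolated)
Conditions: PhI(OAc)2 (2.1 equiv, added over 1 h), Bu4NOAc (1 equiv, buffer), MeCN (5 mM), N2, −20 to 0 °C; then aq Na2S2O4, EtOAc
Reagents that add atoms: none
Why: Proposed new method: oxidative ortho-quinone oxa-Michael flavone annulation, in which PhI(OAc)2 oxidises only the free catechol of 7 (all other oxygens are benzylated) to the electron-poor 4-acyl-3-benzyloxy-o-quinone 8, whose single unsubstituted position next to the acyl group (C6', the β-carbon of the C4'=O enone) is attacked 6-exo-trig by the acetate-activated enol oxygen on the ring-B side of the diketone (attack through carbon would need a four-membered ring), and tautomerisation re-aromatises to catechol 10 with the O1–C8a bond and ring C in place; because 10 is more electron-rich than 7 it is oxidised on to the vinylogous-ester-stabilised quinone 9, so two equivalents of oxidant are used on purpose and dithionite returns 9 to 10; the closest known reaction types are the final five-membered enol-O to o-quinone closure in oxidative catechol/1,3-dicarbonyl benzofuran and coumestan syntheses, the dopaquinone to cyclodopa aza-Michael closure and the oxidative closure of 2,3'-dihydroxybenzophenones to xanthones, none of which has been used to build a 4-pyranone, and no stereocentre is formed.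

Step 7
Reactants: 10 5-(benzyloxy)-2-[3,4-bis(benzyloxy)phenyl]-6,7-dihydroxy-4H-chromen-4-one
Product: 11 bis(tributylammonium) 5-(benzyloxy)-2-[3,4-bis(benzyloxy)phenyl]-4-oxo-4H-chromene-6,7-diyl disulfate
Conditions: Bu3N·SO3 (6 equiv), MeCN, 70 °C
Reagents that add atoms: tributylsulfoammonium betaine (Bu3N·SO3), CCCC[N+](CCCC)(CCCC)S(=O)(=O)[O-]
Why: O-sulfation with an amine–sulfur trioxide complex meets only two free OH groups, so regiochemistry is fixed by the route, and the lipophilic Bu3NH+ ion pair screens the first sulfate charge so that the hindered neighbour also reacts and the salt can be extracted and chromatographed.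

Step 8
Reactants: 11 bis(tributylammonium) 5-(benzyloxy)-2-[3,4-bis(benzyloxy)phenyl]-4-oxo-4H-chromene-6,7-diyl disulfate
Product: 12 bis(tributylammonium) 2-(3,4-dihydroxyphenyl)-5-hydroxy-4-oxo-4H-chromene-6,7-diyl disulfate
Conditions: H2 (1 atm), 10% Pd/C, MeOH, rt
Reagents that add atoms: none
Why: Catalytic hydrogenolysis cleaves all three aryl benzyl ethers at neutral pH, where aryl sulfate monoester anions and the flavone C2=C3 bond are inert.

Step 9
Reactants: 12 bis(tributylammonium) 2-(3,4-dihydroxyphenyl)-5-hydroxy-4-oxo-4H-chromene-6,7-diyl disulfate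
Product: 13 6-hydroxyluteolin 6,7-disulfate, 2-(3,4-dihydroxyphenyl)-5-hydroxy-4-oxo-4H-chromene-6,7-diyl bis(hydrogen sulfate)
Conditions: sulfonated polystyrene cation-exchange resin (H+ form), H2O–MeOH, 0–4 °C; freeze-dry at once
Reagents that add atoms: none
Why: Simple cation exchange (acid–base) swaps Bu3NH+ for H+, and cold, fast handling limits the acid-catalysed hydrolysis of the aryl hydrogen sulfates.

**Compound list**
1 | 2',3',4'-trihydroxyacetophenone (gallacetophenone) | CC(=O)c1ccc(O)c(O)c1O | starting material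
2 | 1-[2-hydroxy-3,4-bis(methoxymethoxy)phenyl]ethanone | CC(=O)c1ccc(OCOC)c(OCOC)c1O | intermediate
3 | 1-[2-(benzyloxy)-3,4-bis(methoxymethoxy)phenyl]ethanone | CC(=O)c1ccc(OCOC)c(OCOC)c1OCc1ccccc1 | intermediate
4 | methyl 3,4-dihydroxybenzoate | COC(=O)c1ccc(O)c(O)c1 | starting material
5 | methyl 3,4-bis(benzyloxy)benzoate | COC(=O)c1ccc(OCc2ccccc2)c(OCc2ccccc2)c1 | intermediate
6 | 1-[2-(benzyloxy)-3,4-bis(methoxymethoxy)phenyl]-3-[3,4-bis(benzyloxy)phenyl]propane-1,3-dione | O=C(CC(=O)c1ccc(OCc2ccccc2)c(OCc2ccccc2)c1)c1ccc(OCOC)c(OCOC)c1OCc1ccccc1 | intermediate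
7 | 1-[2-(benzyloxy)-3,4-dihydroxyphenyl]-3-[3,4-bis(benzyloxy)phenyl]propane-1,3-dione | O=C(CC(=O)c1ccc(OCc2ccccc2)c(OCc2ccccc2)c1)c1ccc(O)c(O)c1OCc1ccccc1 | intermediate
8 | acyclic ortho-quinone, 1-[2-(benzyloxy)-3,4-dioxocyclohexa-1,5-dien-1-yl]-3-[3,4-bis(benzyloxy)phenyl]propane-1,3-dione | O=C(CC(=O)c1ccc(OCc2ccccc2)c(OCc2ccccc2)c1)C1=C(OCc2ccccc2)C(=O)C(=O)C=C1 | intermediate
9 | flavone ortho-quinone, 5-(benzyloxy)-2-[3,4-bis(benzyloxy)phenyl]-4H-chromene-4,6,7-trione | O=C1C=C(c2ccc(OCc3ccccc3)c(OCc3ccccc3)c2)OC2=CC(=O)C(=O)C(OCc3ccccc3)=C12 | intermediate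
10 | 5-(benzyloxy)-2-[3,4-bis(benzyloxy)phenyl]-6,7-dihydroxy-4H-chromen-4-one (5,3',4'-tri-O-benzyl-6-hydroxyluteolin) | O=c1cc(-c2ccc(OCc3ccccc3)c(OCc3ccccc3)c2)oc2cc(O)c(O)c(OCc3ccccc3)c12 | intermediate
11 | bis(tributylammonium) 5-(benzyloxy)-2-[3,4-bis(benzyloxy)phenyl]-4-oxo-4H-chromene-6,7-diyl disulfate | CCCC[NH+](CCCC)CCCC.CCCC[NH+](CCCC)CCCC.O=c1cc(-c2ccc(OCc3ccccc3)c(OCc3ccccc3)c2)oc2cc(OS(=O)(=O)[O-])c(OS(=O)(=O)[O-])c(OCc3ccccc3)c12 | intermediate
12 | bis(tributylammonium) 2-(3,4-dihydroxyphenyl)-5-hydroxy-4-oxo-4H-chromene-6,7-diyl disulfate | CCCC[NH+](CCCC)CCCC.CCCC[NH+](CCCC)CCCC.O=c1cc(-c2ccc(O)c(O)c2)oc2cc(OS(=O)(=O)[O-])c(OS(=O)(=O)[O-])c(O)c12 | intermediate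
13 | 6-hydroxyluteolin 6,7-disulfate (achiral) | O=c1cc(-c2ccc(O)c(O)c2)oc2cc(OS(=O)(=O)O)c(OS(=O)(=O)O)c(O)c12 | target

**Total step count:** 9
**Longest linear sequence:** 8 steps (1 → 2 → 3 → 6 → 7 → 10 → 11 → 12 → 13). Step 3 is the side branch.

**Three steps most likely to fail**

**Step 6 (the proposed new step).**
- Risks:
  - The diketone carbon of one molecule may attack the quinone of another, which gives oligomers. This is the reason for working at 5 mM.
  - Ipso attack at C2' with loss of benzyl alcohol would lead into the 7,8-series.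
  - Quinone 9 may decay before it is reduced.
- Fallback with known chemistry: it sets out from 3 and comes back at 10.
  - Ketone-directed iridium-catalysed ortho C–H borylation of 3 uses B2pin2, [Ir(OMe)(cod)]2 and AsPh3 in octane at 110 °C. C6' is the only C–H ortho to the acetyl group. The product is 1-[2-(benzyloxy)-3,4-bis(methoxymethoxy)-6-(4,4,5,5-tetramethyl-1,3,2-dioxaborolan-2-yl)phenyl]ethanone F1.
  - Sodium perborate in THF–water oxidises the C–B bond to give 1-[2-(benzyloxy)-6-hydroxy-3,4-bis(methoxymethoxy)phenyl]ethanone F2.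
  - Claisen condensation of F2 with 5 (NaH, 3.5 equiv, THF, reflux) gives 1-[2-(benzyloxy)-6-hydroxy-3,4-bis(methoxymethoxy)phenyl]-3-[3,4-bis(benzyloxy)phenyl]propane-1,3-dione F3.
  - HCl in MeOH at 50 °C then brings about the classical cyclodehydration of the o-hydroxy-β-diketone together with MOM cleavage, and this gives 10.

**Step 7.**
- Risk: the second, hindered OH (6-OH, between 5-OBn and the 7-sulfate anion) may stop at the monosulfate.
- Fallback: a neutral protected sulfate diester replaces direct SO3 transfer. It sets out from 10 and comes back at 11.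
  - 2,2,2-Trichloroethyl chlorosulfate (2.5 equiv) with Et3N and DMAP in THF, 0 °C to rt, gives the uncharged, silica-stable 5-(benzyloxy)-2-[3,4-bis(benzyloxy)phenyl]-4-oxo-4H-chromene-6,7-diyl bis(2,2,2-trichloroethyl) disulfate F4.
  - Zinc dust and ammonium formate in MeOH fragment both trichloroethyl groups to give diammonium 5-(benzyloxy)-2-[3,4-bis(benzyloxy)phenyl]-4-oxo-4H-chromene-6,7-diyl disulfate F5.
  - Co-evaporation with Bu3N (2.2 equiv) from MeOH exchanges the cation and gives 11.

**Step 9.**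
- Risk: the free bis(hydrogen sulfate) can hydrolyse itself as the resin eluate is concentrated.
- Fallback: stoichiometric precipitation metathesis replaces resin exchange. It sets out from 12 and comes back at 13.
  - Barium acetate (1.0 equiv) in aqueous MeOH, followed by acetone, precipitates barium 2-(3,4-dihydroxyphenyl)-5-hydroxy-4-oxo-4H-chromene-6,7-diyl disulfate F6.
  - F6 is suspended in ice water and treated with exactly 1.00 equiv of cold dilute H2SO4.
  - The insoluble barium salt is centrifuged off, and the dilute, salt-free solution of 13 is freeze-dried.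

**Further compounds**
F1 | step 6 | 1-[2-(benzyloxy)-3,4-bis(methoxymethoxy)-6-(4,4,5,5-tetramethyl-1,3,2-dioxaborolan-2-yl)phenyl]ethanone | CC(=O)c1c(B2OC(C)(C)C(C)(C)O2)cc(OCOC)c(OCOC)c1OCc1ccccc1
F2 | step 6 | 1-[2-(benzyloxy)-6-hydroxy-3,4-bis(methoxymethoxy)phenyl]ethanone | CC(=O)c1c(O)cc(OCOC)c(OCOC)c1OCc1ccccc1
F3 | step 6 | 1-[2-(benzyloxy)-6-hydroxy-3,4-bis(methoxymethoxy)phenyl]-3-[3,4-bis(benzyloxy)phenyl]propane-1,3-dione | O=C(CC(=O)c1ccc(OCc2ccccc2)c(OCc2ccccc2)c1)c1c(O)cc(OCOC)c(OCOC)c1OCc1ccccc1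
F4 | step 7 | 5-(benzyloxy)-2-[3,4-bis(benzyloxy)phenyl]-4-oxo-4H-chromene-6,7-diyl bis(2,2,2-trichloroethyl) disulfate | O=c1cc(-c2ccc(OCc3ccccc3)c(OCc3ccccc3)c2)oc2cc(OS(=O)(=O)OCC(Cl)(Cl)Cl)c(OS(=O)(=O)OCC(Cl)(Cl)Cl)c(OCc3ccccc3)c12
F5 | step 7 | diammonium 5-(benzyloxy)-2-[3,4-bis(benzyloxy)phenyl]-4-oxo-4H-chromene-6,7-diyl disulfate | [NH4+].[NH4+].O=c1cc(-c2ccc(OCc3ccccc3)c(OCc3ccccc3)c2)oc2cc(OS(=O)(=O)[O-])c(OS(=O)(=O)[O-])c(OCc3ccccc3)c12
F6 | step 9 | barium 2-(3,4-dihydroxyphenyl)-5-hydroxy-4-oxo-4H-chromene-6,7-diyl disulfate | [Ba+2].O=c1cc(-c2ccc(O)c(O)c2)oc2cc(OS(=O)(=O)[O-])c(OS(=O)(=O)[O-])c(O)c12
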